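**Strategy (eremophilane numbering).** The target is an isomer of an acyclic polyene ester, and the route folds that chain in one step. The feature exploited is the heteroannular diene C2=C1–C10=C9 conjugated to the C8 ketone, flanked by the all-cis C3–O/C4–Me/C5–Me triad of ring A. Disconnecting C3–C4 and C5–C10 reveals an axially chiral (E)-1-acyloxyvinylallenyl ketone, tethered from the allene terminus C9 through C8(=O)–C7(=CMe2)–C6H2 to a tiglyl-type alkene. Its intramolecular Diels–Alder reaction closes rings A and B and sets C3, C4 and the quaternary C5 by axis-to-centre transfer. The spare allene π bond is left as the C9=C10 enone bond.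

Key step: step 14

Remark: the target SMILES is read as (3S,4R,5R,6′S) with C3–O, C4–Me and C5–Me on one face. Core atoms keep eremophilane numbers in all intermediates. The C7 centre of 9–11 and the C8 carbinol centre of 14 and 16–18 are racemic, which is harmless because both carbons become sp2. Allene axes are written with the extended-tetrahedral @/@@ convention and explicit H.

Step 1
Reactants: 1 (S)-2-methylbutan-1-ol
Product: 2 (S)-2-methylbutanal
Conditions: TEMPO (cat.), PhI(OAc)2, CH2Cl2, 0 °C to rt; solution used directly
Reagents that add atoms: none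
Why: The oxoammonium (TEMPO) oxidation stops at the aldehyde under non-basic conditions, so the chiral-pool α-stereocentre should not epimerise.

Step 2
Reactants: 2 (S)-2-methylbutanal; 3 triethyl (E)-4-phosphonocrotonate
Product: 4 ethyl (2E,4E,6S)-6-methylocta-2,4-dienoate
Conditions: LiHMDS, THF, −78 °C, then 2, −78 to 0 °C
Reagents that add atoms: none
Why: The vinylogous Horner–Wadsworth–Emmons olefination of the stabilised anion should give the (2E,4E)-dienoate, and adding the aldehyde to the preformed anion in the cold spares the C6′ centre.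

Step 3
Reactants: 4 ethyl (2E,4E,6S)-6-methylocta-2,4-dienoate
Product: 5 (2E,4E,6S)-6-methylocta-2,4-dienoic acid
Conditions: LiOH, THF/MeOH/H2O, rt; then 1 M HCl
Reagents that add atoms: lithium hydroxide, [Li+].[OH-]
Why: Plain saponification touches neither the diene geometry nor the remote stereocentre.

Step 4
Reactants: 6 (E)-2-methylbut-2-en-1-ol
Product: 7 (E)-1-bromo-2-methylbut-2-ene
Conditions: PBr3, Et2O, −10 °C
Reagents that add atoms: phosphorus tribromide, BrP(Br)Br
Why: SN2 bromination of the primary allylic alcohol in the cold should keep the E geometry that later encodes the cis C4/C5 methyl pair.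

Step 5
Reactants: 8 ethyl 3-methylbut-2-enoate; 7 (E)-1-bromo-2-methylbut-2-ene
Product: 9 ethyl (4E)-4-methyl-2-(prop-1-en-2-yl)hex-4-enoate (racemic)
Conditions: LDA, THF/DMPU, −78 °C; then 7, −78 to −20 °C
Reagents that add atoms: none
Why: In this deconjugative α-alkylation the extended dienolate reacts at Cα with the primary allylic bromide (SN2), which forms C6–C7; the C7 centre is erased in step 7.

Step 6
Reactants: 9 ethyl (4E)-4-methyl-2-(prop-1-en-2-yl)hex-4-enoate
Product: 10 (4E)-4-methyl-2-(prop-1-en-2-yl)hex-4-en-1-ol
Conditions: LiAlH4, Et2O, 0 °C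
Reagents that add atoms: none
Why: Hydride reduction of the ester leaves the isolated alkenes untouched.

Step 7
Reactants: 10 (4E)-4-methyl-2-(prop-1-en-2-yl)hex-4-en-1-ol
Product: 12 (4E)-4-methyl-2-(propan-2-ylidene)hex-4-enal, via deconjugated aldehyde 11 (not isolated)
Conditions: Dess–Martin periodinane, CH2Cl2, 0 °C to rt; then DBU (cat.), rt
Reagents that add atoms: none
Why: Dess–Martin oxidation followed by base-catalysed prototropic conjugation should move the isopropenyl double bond into the tetrasubstituted conjugated position (C7=C11).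

Step 8
Reactants: 12 (4E)-4-methyl-2-(propan-2-ylidene)hex-4-enal; 13 propargyl bromide
Product: 14 (7E)-7-methyl-5-(propan-2-ylidene)non-7-en-1-yn-4-ol (racemic)
Conditions: Zn dust, THF, 0 °C; aqueous work-up
Reagents that add atoms: none
Why: In this Barbier-type propargylation the allenylzinc species adds 1,2 to the enal in the SE2′ sense, which should give the homopropargylic alcohol (C8–C9 bond).

Step 9
Reactants: 14 (7E)-7-methyl-5-(propan-2-ylidene)non-7-en-1-yn-4-ol; 15 (E)-2-bromovinylboronic acid MIDA ester
Product: 16 (1E,9E)-6-hydroxy-9-methyl-7-(propan-2-ylidene)undeca-1,9-dien-3-yn-1-ylboronic acid MIDA ester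
Conditions: PdCl2(PPh3)2 (cat.), CuI (cat.), Et3N, THF, rt
Reagents that add atoms: none
Why: Sonogashira coupling proceeds with retention at the vinyl bromide, and the sp3-hybridised MIDA boron is inert under anhydrous amine conditions, so the E C2=C3 unit is taken over intact.

Step 10
Reactants: 16 enynyl MIDA boronate
Product: 17 potassium (1E,9E)-6-hydroxy-9-methyl-7-(propan-2-ylidene)undeca-1,9-dien-3-yn-1-yltrifluoroborate
Conditions: KHF2 (aq.), MeOH, 70 °C
Reagents that add atoms: potassium hydrogen difluoride, F.[F-].[K+]
Why: Fluoride exchange converts the MIDA boronate into the trifluoroborate required for the copper coupling without touching the alkene geometry.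

Step 11
Reactants: 17 potassium enynyltrifluoroborate; 5 (2E,4E,6S)-6-methylocta-2,4-dienoic acid
Product: 18 (1E,9E)-6-hydroxy-9-methyl-7-(propan-2-ylidene)undeca-1,9-dien-3-yn-1-yl (2E,4E,6S)-6-methylocta-2,4-dienoate
Conditions: CuBr (cat.), DMAP (cat.), 4 Å MS, O2 (1 atm), MeCN, 60 °C
Reagents that add atoms: none
Why: The Chan–Lam-type oxidative copper coupling of alkenyltrifluoroborates with carboxylic acids is stereoretentive, so it should deliver the (E)-enol ester that direct enolisation methods cannot guarantee.

Step 12
Reactants: 18 enol ester alcohol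
Product: 19 (1E,9E)-9-methyl-6-oxo-7-(propan-2-ylidene)undeca-1,9-dien-3-yn-1-yl (2E,4E,6S)-6-methylocta-2,4-dienoate
Conditions: Dess–Martin periodinane, CH2Cl2, 0 °C; non-basic work-up, used at once
Reagents that add atoms: none
Why: Dess–Martin oxidation is neutral to weakly acidic, so it should spare the enol ester and avoid a premature, racemic alkyne-to-allene shift.

Step 13
Reactants: 19 β,γ-alkynyl ketone
Product: 20 (1E,9E)-9-methyl-6-oxo-7-(propan-2-ylidene)undeca-1,3,4,9-tetraen-1-yl (2E,4E,6S)-6-methylocta-2,4-dienoate with (Ra) 3,4-diene axis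
Conditions: quinidine- or quinine-derived tertiary-amine squaramide (10 mol %; the pseudoenantiomer that gives the drawn axis), PhMe, −30 °C; short silica plug
Reagents that add atoms: none
Why: Proposed new method: the C9 methylene between ketone and alkyne is the most acidic site, so the catalyst amine should remove one enantiotopic proton while the squaramide N–H bonds hold the enynolate oxygen, and the ammonium ion should return the proton to C1 on the same face (suprafacial 1,3-shift), letting the chiral pocket choose the axis while conjugation with ketone and vinyl group makes the allene the sink; the closest known reaction type is the chiral Brønsted-base-catalysed isomerisation of 3-alkynoates to axially chiral allenoates.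

Step 14
Reactants: 20 (Ra)-acyloxyvinylallenyl ketone
Product: 21 (1R,2S,8aR)-1,8a-dimethyl-6-oxo-7-(propan-2-ylidene)-1,2,6,7,8,8a-hexahydronaphthalen-2-yl (2E,4E,6S)-6-methylocta-2,4-dienoate (target)
Conditions: PhMe (high dilution), BHT (cat.), silanised glass, Ar, 100 °C
Reagents that add atoms: none
Why: On heating, the s-cis diene C3=C2–C1=C10 of 20 and the C4=C5 alkene should combine in a concerted suprafacial [4+2] cycloaddition that forms C3–C4 and C5–C10, while the orthogonal C9=C10 π bond of the allene takes no part and emerges as the enone double bond, so 21 is reached directly at the dienone oxidation level. The closest known reaction type is the intramolecular Diels–Alder reaction of vinylallenes carrying the alkene on the allene terminus, which gives hexalins with a heteroannular diene and profits from release of allene strain and from an s-cis conformer without an inside substituent at C10. Ring A is the six-membered ring of the cycloaddition itself, and ring B (C5–C6–C7–C8–C9–C10) is closed in the fused mode by the three-atom tether C6–C7–C8 (type 1 IMDA). Because the substituents of C9 stand perpendicular to the diene plane, the alkene can reach only the diene face on which C8 stands, so the (Ra) axis fixes the absolute sense at C3 and C5; the short tether can span C5 and C9 only with C6 exo, which places the C5 methyl and, through the E alkene, the C4 methyl endo, and the outside (E) acyloxy group therefore ends cis to both, i.e. 3S,4R,5R. The step needs periselectivity over [2+2], ene, Nazarov and furan-forming pathways and retention of the axis, which neutral, metal-free, acid- and base-free conditions at high dilution, the conformational bias of the C7 isopropylidene group and the inability of the dienoate alkene to reach the diene should secure.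

**Compound list**
1 | (S)-2-methylbutan-1-ol | CC[C@H](C)CO | starting material
2 | (S)-2-methylbutanal | CC[C@H](C)C=O | intermediate
3 | triethyl (E)-4-phosphonocrotonate | CCOC(=O)/C=C/CP(=O)(OCC)OCC | starting material
4 | ethyl (2E,4E,6S)-6-methylocta-2,4-dienoate | CC[C@H](C)/C=C/C=C/C(=O)OCC | intermediate
5 | (2E,4E,6S)-6-methylocta-2,4-dienoic acid | CC[C@H](C)/C=C/C=C/C(=O)O | intermediate
6 | (E)-2-methylbut-2-en-1-ol | C/C=C(\C)CO | starting material
7 | (E)-1-bromo-2-methylbut-2-ene | C/C=C(\C)CBr | intermediate
8 | ethyl 3-methylbut-2-enoate | CCOC(=O)C=C(C)C | starting material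
9 | ethyl (4E)-4-methyl-2-(prop-1-en-2-yl)hex-4-enoate (racemic) | CCOC(=O)C(C(C)=C)C/C(C)=C/C | intermediate
10 | (4E)-4-methyl-2-(prop-1-en-2-yl)hex-4-en-1-ol (racemic) | OCC(C(C)=C)C/C(C)=C/C | intermediate
11 | (4E)-4-methyl-2-(prop-1-en-2-yl)hex-4-enal (not isolated) | O=CC(C(C)=C)C/C(C)=C/C | intermediate
12 | (4E)-4-methyl-2-(propan-2-ylidene)hex-4-enal | O=CC(=C(C)C)C/C(C)=C/C | intermediate
13 | propargyl bromide | C#CCBr | starting material
14 | (7E)-7-methyl-5-(propan-2-ylidene)non-7-en-1-yn-4-ol (racemic) | C#CCC(O)C(=C(C)C)C/C(C)=C/C | intermediate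
15 | (E)-2-bromovinylboronic acid MIDA ester | C[N+]12CC(=O)O[B-]1(/C=C/Br)OC(=O)C2 | starting material
16 | (1E,9E)-6-hydroxy-9-methyl-7-(propan-2-ylidene)undeca-1,9-dien-3-yn-1-ylboronic acid MIDA ester | C[N+]12CC(=O)O[B-]1(/C=C/C#CCC(O)C(=C(C)C)C/C(C)=C/C)OC(=O)C2 | intermediate
17 | potassium (1E,9E)-6-hydroxy-9-methyl-7-(propan-2-ylidene)undeca-1,9-dien-3-yn-1-yltrifluoroborate | [K+].F[B-](F)(F)/C=C/C#CCC(O)C(=C(C)C)C/C(C)=C/C | intermediate
18 | (1E,9E)-6-hydroxy-9-methyl-7-(propan-2-ylidene)undeca-1,9-dien-3-yn-1-yl (2E,4E,6S)-6-methylocta-2,4-dienoate | CC[C@H](C)/C=C/C=C/C(=O)O/C=C/C#CCC(O)C(=C(C)C)C/C(C)=C/C | intermediate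
19 | (1E,9E)-9-methyl-6-oxo-7-(propan-2-ylidene)undeca-1,9-dien-3-yn-1-yl (2E,4E,6S)-6-methylocta-2,4-dienoate | CC[C@H](C)/C=C/C=C/C(=O)O/C=C/C#CCC(=O)C(=C(C)C)C/C(C)=C/C | intermediate
20 | (Ra)-(1E,9E)-9-methyl-6-oxo-7-(propan-2-ylidene)undeca-1,3,4,9-tetraen-1-yl (2E,4E,6S)-6-methylocta-2,4-dienoate | CC[C@H](C)/C=C/C=C/C(=O)O/C=C/C([H])=[C@]=C([H])C(=O)C(=C(C)C)C/C(C)=C/C | intermediate
21 | (3S,4R,5R)-8-oxoeremophila-1,9,7(11)-trien-3-yl (2E,4E,6S)-6-methylocta-2,4-dienoate | CC[C@H](C)/C=C/C=C/C(=O)O[C@H]1C=CC2=CC(=O)C(=C(C)C)C[C@]2(C)[C@H]1C | target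

**Totals.** Total step count: 14. Longest linear sequence: 11 steps (steps 4–14, from 6 to 21).

**Steps most likely to fail**

1. **Step 13 (labelled).** What may go wrong:
   - poor face discrimination in the reprotonation;
   - background isomerisation on glass or silica;
   - erosion of the axis by reversible deprotonation;
   - addition of the amine to the allenone.

   The fallback uses known chemistry, sets out from 19 and returns at 21. Catalytic triethylamine effects the standard base-mediated propargyl-to-allenyl ketone shift and should convert 19 into 20 together with its (Sa)-axis epimer F1. Heating the pair as in step 14 should translate each axis faithfully and give 21 beside its (3R,4S,5S,6′S)-diastereomer F2. The side-chain centre makes these two diastereomers, so they would be separated by preparative HPLC on a polysaccharide chiral phase. Control of the core is thereby moved from catalysis to separation.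

2. **Step 14 (key step).** What may go wrong: the cycloaddition is too slow relative to loss of the axis by enolisation, acid-triggered Nazarov-type closure of the allenyl vinyl ketone, cycloisomerisation to a furan, or ene and [2+2] pathways.

   The fallback sets out from 20 and returns at 21. Luche reduction (NaBH4, CeCl3, MeOH, −78 °C) should give the (Ra)-allenol F3 as both C8 epimers. F3 has no acidic γ-hydrogen, so it cannot racemise, and it is no Nazarov or furan precursor. It should tolerate xylene at 140 °C for the same cycloaddition, giving the 8-hydroxy cycloadduct F4. MnO2 oxidation of the doubly allylic alcohol then returns to 21.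

3. **Step 11.** What may go wrong: protodeboronation, competing O-alkenylation of the free carbinol, and autoxidation of the doubly allylic C6 methylene under Cu/O2.

   The fallback sets out from 16 and returns at 21; boron is carried through the cycloaddition and the C3–O bond is made afterwards.
   - Dess–Martin oxidation should give the β,γ-ynone MIDA boronate F5.
   - The proton shift of step 13 should give the (Ra)-allenone MIDA boronate F6.
   - Heating in dioxane should give the C3-boryl cycloadduct F7. This is a 1-boryl diene with boron outside, so boron ends on the β face.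
   - Sodium perborate in THF/water should release and oxidise the allylic boronate with retention to the 3β-alcohol F8.
   - Yamaguchi esterification with 5 gives 21.

**Further compounds**
F1 | step 13 | (Sa)-axis epimer of 20 | CC[C@H](C)/C=C/C=C/C(=O)O/C=C/C([H])=[C@@]=C([H])C(=O)C(=C(C)C)C/C(C)=C/C
F2 | step 13 | (3R,4S,5S)-8-oxoeremophila-1,9,7(11)-trien-3-yl (2E,4E,6S)-6-methylocta-2,4-dienoate | CC[C@H](C)/C=C/C=C/C(=O)O[C@@H]1C=CC2=CC(=O)C(=C(C)C)C[C@@]2(C)[C@@H]1C
F3 | step 14 | (Ra)-(1E,9E)-6-hydroxy-9-methyl-7-(propan-2-ylidene)undeca-1,3,4,9-tetraen-1-yl (2E,4E,6S)-6-methylocta-2,4-dienoate (C8 epimers) | CC[C@H](C)/C=C/C=C/C(=O)O/C=C/C([H])=[C@]=C([H])C(O)C(=C(C)C)C/C(C)=C/C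
F4 | step 14 | (3S,4R,5R)-8-hydroxyeremophila-1,9,7(11)-trien-3-yl (2E,4E,6S)-6-methylocta-2,4-dienoate (C8 epimers) | CC[C@H](C)/C=C/C=C/C(=O)O[C@H]1C=CC2=CC(O)C(=C(C)C)C[C@]2(C)[C@H]1C
F5 | step 11 | (1E,9E)-9-methyl-6-oxo-7-(propan-2-ylidene)undeca-1,9-dien-3-yn-1-ylboronic acid MIDA ester | C[N+]12CC(=O)O[B-]1(/C=C/C#CCC(=O)C(=C(C)C)C/C(C)=C/C)OC(=O)C2
F6 | step 11 | (Ra)-(1E,9E)-9-methyl-6-oxo-7-(propan-2-ylidene)undeca-1,3,4,9-tetraen-1-ylboronic acid MIDA ester | C[N+]12CC(=O)O[B-]1(/C=C/C([H])=[C@]=C([H])C(=O)C(=C(C)C)C/C(C)=C/C)OC(=O)C2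
F7 | step 11 | 8-oxoeremophila-1,9,7(11)-trien-3β-ylboronic acid MIDA ester (4β,5β-dimethyl) | C[N+]12CC(=O)O[B-]1([C@H]3C=CC4=CC(=O)C(=C(C)C)C[C@]4(C)[C@H]3C)OC(=O)C2
F8 | step 11 | (3S,4R,5R)-3-hydroxyeremophila-1,9,7(11)-trien-8-one | O[C@H]1C=CC2=CC(=O)C(=C(C)C)C[C@]2(C)[C@H]1C
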